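**Plan**
- Retrosynthesis: cut the C15 and C9 ester C–O bonds and return the lactone carbonyl C12 to a lactol methyl ether; cut C7–C8 by a retro-Claisen shift, which re-expands the ten-membered carbocycle to a 12-membered lactone (C9–O–C13); then cut that lactone C–O bond, the dihydrofuran (C7=C11 by metathesis, O6–C12 acetal) and the C1=C10 and C4=C5 bonds (two Z-selective olefinations).
- Enabling feature: C9 (oxygen-bearing) and C7 are 1,3 across C8, and C7 carries the exocyclic C11=C13 methylene. The array C9(=O)–C8–C7–C11=C13 is therefore a Claisen retron whose allyl half is the α-methylene lactone ring and whose ketone half lies in the ten-membered ring.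
- Forward order: linear chain C9→C7 from (S)-but-3-ene-1,2-diol; then the 2-methoxy-2,5-dihydrofuran (O6, C12, C11, C7, C6); then the 12-membered lactone; then ring contraction to the ten-membered ring with the cis-fused oxacycle; then C9 reduction, the two esters, and oxidation of the acetal to the lactone.
- Stereochemistry: C6 from the chiral-pool diol; C7 from C6 in the ring contraction; C9 by CBS reduction; both trisubstituted alkene geometries from Still–Gennari olefinations.

Key step: step 18

Remark: germacrane-type locants are used (ring C1–C10; C11–C13 the lactone side chain; C14 on C10; C15 on C4). In CIP terms the target is (1(10)Z,4Z,6R,7R,9S): C9 cis to C2, C15 cis to C6, cis-fused lactone.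

**Route**

Step 1
Reactants: 1 methyl 2-[bis(2,2,2-trifluoroethoxy)phosphoryl]acetate; 2 1-[(3-bromopropoxy)methyl]-4-methoxybenzene
Product: 3 methyl 2-[bis(2,2,2-trifluoroethoxy)phosphoryl]-5-[(4-methoxybenzyl)oxy]pentanoate (racemic)
Conditions: NaH, DMF, 0 °C; then 2, NaI (cat.), rt (1 in excess)
Reagents that add atoms: none
Why: The sodium salt of the stabilised phosphonoacetate should be C-alkylated once by the primary bromide (SN2 phosphonate alkylation), excess 1 suppressing dialkylation; the new centre is lost in step 4.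

Step 2
Reactants: 4 (S)-but-3-ene-1,2-diol
Product: 5 (S)-3,4-bis(triethylsilyloxy)but-1-ene
Conditions: TESCl, imidazole, CH2Cl2, 0 °C to rt
Reagents that add atoms: chlorotriethylsilane, CC[Si](Cl)(CC)CC
Why: Both hydroxyls should silylate under standard imidazole conditions (silyl ether formation) without touching the stereocentre, which becomes C6.

Step 3
Reactants: 5 (S)-3,4-bis(triethylsilyloxy)but-1-ene
Product: 6 (S)-2-(triethylsilyloxy)but-3-enal
Conditions: (COCl)2, DMSO, CH2Cl2, −78 to −40 °C; Et3N, −78 to 0 °C; used at once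
Reagents that add atoms: none
Why: Under Swern conditions a primary triethylsilyl ether is cleaved and oxidised in the same flask while the secondary one survives (Swern oxidation of a primary TES ether); low temperature and immediate use should protect the α-centre.

Step 4
Reactants: 6 (S)-2-(triethylsilyloxy)but-3-enal; 3 methyl 2-[bis(2,2,2-trifluoroethoxy)phosphoryl]-5-[(4-methoxybenzyl)oxy]pentanoate
Product: 7 methyl (2Z,4S)-2-[3-(4-methoxybenzyloxy)propyl]-4-(triethylsilyloxy)hexa-2,5-dienoate
Conditions: 3, KHMDS, 18-crown-6, THF, −78 °C; then 6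
Reagents that add atoms: none
Why: The Still–Gennari variant of the Horner–Wadsworth–Emmons reaction with an α-alkyl bis(trifluoroethyl)phosphonate should give the Z-trisubstituted enoate (ester carbon C15 cis to C6) at a temperature where the aldehyde should neither epimerise nor isomerise.

Step 5
Reactants: 7 methyl (2Z,4S)-2-[3-(4-methoxybenzyloxy)propyl]-4-(triethylsilyloxy)hexa-2,5-dienoate
Product: 8 (2Z,4S)-2-[3-(4-methoxybenzyloxy)propyl]-4-(triethylsilyloxy)hexa-2,5-dien-1-ol
Conditions: DIBAL-H, CH2Cl2, −78 °C; Rochelle salt work-up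
Reagents that add atoms: none
Why: DIBAL-H should reduce the conjugated ester to the allylic alcohol C15–OH (1,2-reduction) while silyl and PMB ethers stay intact.

Step 6
Reactants: 8 (2Z,4S)-2-[3-(4-methoxybenzyloxy)propyl]-4-(triethylsilyloxy)hexa-2,5-dien-1-ol
Product: 9 (2Z,4S)-1-(tert-butyldimethylsilyloxy)-2-[3-(4-methoxybenzyloxy)propyl]-4-(triethylsilyloxy)hexa-2,5-diene
Conditions: TBSCl, imidazole, DMF, rt
Reagents that add atoms: tert-butyldimethylsilyl chloride, CC(C)(C)[Si](C)(C)Cl
Why: Silylation of the primary allylic alcohol is routine and gives a C15 protecting group that outlasts the later TES removal.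

Step 7
Reactants: 9 (2Z,4S)-1-(tert-butyldimethylsilyloxy)-2-[3-(4-methoxybenzyloxy)propyl]-4-(triethylsilyloxy)hexa-2,5-diene
Product: 10 (4Z,6S)-4-[(tert-butyldimethylsilyloxy)methyl]-6-(triethylsilyloxy)octa-4,7-dien-1-ol
Conditions: DDQ, CH2Cl2/pH 7 buffer, 0 °C
Reagents that add atoms: none
Why: Oxidative PMB cleavage with DDQ in buffered wet CH2Cl2 should free the C1 alcohol and leave silyl ethers and alkenes untouched.

Step 8
Reactants: 10 (4Z,6S)-4-[(tert-butyldimethylsilyloxy)methyl]-6-(triethylsilyloxy)octa-4,7-dien-1-ol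
Product: 11 (4Z,6S)-4-[(tert-butyldimethylsilyloxy)methyl]-6-(triethylsilyloxy)octa-4,7-dienal
Conditions: Dess–Martin periodinane, NaHCO3, CH2Cl2, rt
Reagents that add atoms: none
Why: Dess–Martin oxidation under buffered neutral conditions should give the C1 aldehyde, which has no α-stereocentre to lose.

Step 9
Reactants: 11 (4Z,6S)-4-[(tert-butyldimethylsilyloxy)methyl]-6-(triethylsilyloxy)octa-4,7-dienal; 12 ethyl 2-[bis(2,2,2-trifluoroethoxy)phosphoryl]propanoate
Product: 13 ethyl (2Z,6Z,8S)-6-[(tert-butyldimethylsilyloxy)methyl]-2-methyl-8-(triethylsilyloxy)deca-2,6,9-trienoate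
Conditions: 12, KHMDS, 18-crown-6, THF, −78 °C; then 11
Reagents that add atoms: none
Why: A second Still–Gennari olefination with the α-methyl phosphonate should give the Z-(angelate-type) enoate, C9 cis to C2, which fixes the C1=C10 geometry.

Step 10
Reactants: 13 ethyl (2Z,6Z,8S)-6-[(tert-butyldimethylsilyloxy)methyl]-2-methyl-8-(triethylsilyloxy)deca-2,6,9-trienoate
Product: 14 ethyl (2Z,6Z,8S)-6-[(tert-butyldimethylsilyloxy)methyl]-8-hydroxy-2-methyldeca-2,6,9-trienoate
Conditions: PPTS (cat.), MeOH, 0 °C
Reagents that add atoms: none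
Why: Mild acid methanolysis should cleave the secondary TES ether much faster than the primary TBS ether (selective desilylation), freeing O6 without ionising the bis-allylic carbinol.

Step 11
Reactants: 15 2-methylidenepropane-1,3-diol
Product: 16 2-(hydroxymethyl)prop-2-en-1-yl acetate
Conditions: Ac2O (substoichiometric), Et3N, CH2Cl2, 0 °C (diol in excess)
Reagents that add atoms: acetic anhydride, CC(=O)OC(C)=O
Why: Acylation of the symmetric diol in excess should favour the monoacetate, which will carry the C13 oxygen.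

Step 12
Reactants: 16 2-(hydroxymethyl)prop-2-en-1-yl acetate
Product: 17 2-formylprop-2-en-1-yl acetate
Conditions: MnO2, CH2Cl2, rt
Reagents that add atoms: none
Why: MnO2 oxidises the allylic alcohol to the enal (allylic oxidation) and leaves the acetate alone.

Step 13
Reactants: 17 2-formylprop-2-en-1-yl acetate
Product: 18 2-(dimethoxymethyl)prop-2-en-1-yl acetate
Conditions: HC(OMe)3, PPTS (cat.), CH2Cl2, rt
Reagents that add atoms: trimethyl orthoformate, COC(OC)OC
Why: Acid-catalysed acetalisation with the orthoformate as methoxy source and water scavenger should give the dimethyl acetal of the enal.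

Step 14
Reactants: 14 ethyl (2Z,6Z,8S)-6-[(tert-butyldimethylsilyloxy)methyl]-8-hydroxy-2-methyldeca-2,6,9-trienoate; 18 2-(dimethoxymethyl)prop-2-en-1-yl acetate
Product: 19 ethyl (2Z,6Z,8S)-8-{[2-(acetoxymethyl)-1-methoxyprop-2-en-1-yl]oxy}-6-[(tert-butyldimethylsilyloxy)methyl]-2-methyldeca-2,6,9-trienoate (both acetal epimers)
Conditions: 18 (excess), PPTS (cat.), 5 Å molecular sieves, toluene, rt
Reagents that add atoms: none
Why: Transacetalisation should exchange one methoxy group of the allylic acetal for O6 (excess 18, methanol trapped by the sieves); the C6–O bond is not broken, so C6 keeps its configuration, and the new acetal centre C12 forms as two epimers that both serve.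

Step 15
Reactants: 19 ethyl (2Z,6Z,8S)-8-{[2-(acetoxymethyl)-1-methoxyprop-2-en-1-yl]oxy}-6-[(tert-butyldimethylsilyloxy)methyl]-2-methyldeca-2,6,9-trienoate
Product: 20 ethyl (2Z,6Z)-7-[(2R)-4-(acetoxymethyl)-5-methoxy-2,5-dihydrofuran-2-yl]-6-[(tert-butyldimethylsilyloxy)methyl]-2-methylhepta-2,6-dienoate (both acetal epimers)
Conditions: Grubbs second-generation catalyst (5 mol %), CH2Cl2 (dilute), 40 °C
Reagents that add atoms: none
Why: Ring-closing metathesis should start at the monosubstituted vinyl group and close onto the 1,1-disubstituted alkene to give the five-membered 2,5-dihydrofuran (C7=C11), the trisubstituted alkenes being inert.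

Step 16
Reactants: 20 ethyl (2Z,6Z)-7-[(2R)-4-(acetoxymethyl)-5-methoxy-2,5-dihydrofuran-2-yl]-6-[(tert-butyldimethylsilyloxy)methyl]-2-methylhepta-2,6-dienoate
Product: 21 (2Z,6Z)-6-[(tert-butyldimethylsilyloxy)methyl]-7-[(2R)-4-(hydroxymethyl)-5-methoxy-2,5-dihydrofuran-2-yl]-2-methylhepta-2,6-dienoic acid
Conditions: LiOH, THF/MeOH/H2O, rt; pH 5 buffer work-up at 0 °C
Reagents that add atoms: lithium hydroxide, [Li+].[OH-]
Why: Saponification should cleave the acetate and the ethyl ester together, the acetal and silyl ether being base-stable; buffered work-up avoids ionising the allylic acetal.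

Step 17
Reactants: 21 (2Z,6Z)-6-[(tert-butyldimethylsilyloxy)methyl]-7-[(2R)-4-(hydroxymethyl)-5-methoxy-2,5-dihydrofuran-2-yl]-2-methylhepta-2,6-dienoic acid
Product: 22 12-membered lactone of 21 (C9 carboxyl esterified by the C13 oxygen; ring C9–O–C13–C11–C7–C6–C5–C4–C3–C2–C1–C10, bridged by O6–C12(OMe); 6R; C9 cis to C2; C15 cis to C6)
Conditions: PPh3, DIAD, toluene, 0 °C to rt, slow addition of 21 (high dilution)
Reagents that add atoms: none
Why: Mitsunobu macrolactonisation activates the primary allylic alcohol and not the acid, so the Z-α-methyl enoate cannot isomerise through an activated acyl species; SN2 attack of the carboxylate at C13 should close the 12-membered ring.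

Step 18
Reactants: 22 12-membered lactone (C9–O–C13) bridged by the 2-methoxy-2,5-dihydrofuran
Product: 24 (1(10)Z,4Z,6R,7R)-15-(tert-butyldimethylsilyloxy)-12-methoxy-6,12-epoxygermacra-1(10),4,11(13)-trien-9-one, via macrocyclic 2-alkoxydiene 23 (not isolated)
Conditions: Cp2TiMe2, toluene, 75 °C, dark; then 125 °C (sealed, base-washed glass)
Reagents that add atoms: dimethyltitanocene, C[Ti](C)(C1C=CC=C1)C1C=CC=C1
Why: Proposed new method: Cp2Ti=CH2 from Cp2TiMe2 should convert the only carbonyl, the conjugated lactone C9=O, into the exocyclic enol ether 23, whose allyl vinyl ether array C8=C9–O–C13–C11=C7 should then undergo a concerted [3,3] (Claisen) shift that makes C7–C8 and breaks O–C13, so that O, C13 and C11 leave the ring, C8 enters it, and the 12-membered oxacycle contracts to the ten-membered carbocycle with C9 as ketone and C11=C13 as the exocyclic methylene. The closest known reaction types are the lactone methylenation/Claisen ring expansion of 2-methylene-6-vinyltetrahydropyrans and the ester-enolate Claisen ring contraction of macrolides; a two-atom enol-ether contraction onto a medium ring is the extension proposed here. The ten-membered ring closes through a chair-like six-centre transition state bridged onto the forming ring at C9 and C7, with the vinyl ether lying away from the dihydrofuran. The only new stereocentre, C7, should be set by C6: the dihydrofuran holds O6 in the plane of C7=C11 and C5 out of it, and the short tether C10=C1–C2–C3–C4 from C9 to C5 (one cis and one trans double bond) should reach C7 only over the face that carries C5, which gives the cis ring fusion (7R from 6R). The step needs this facial selectivity and also [3,3] over a [1,5]-hydrogen shift of the Z-2-alkoxydiene and over Cope rearrangement of the C10=C1/C4=C5 1,5-diene; the first rests on the tether, the others on the lower barrier expected for a 2-substituted allyl vinyl ether, and the ring keeps C1=C10 cis.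

Step 19
Reactants: 24 (1(10)Z,4Z,6R,7R)-15-(tert-butyldimethylsilyloxy)-12-methoxy-6,12-epoxygermacra-1(10),4,11(13)-trien-9-one
Product: 25 (1(10)Z,4Z,6R,7R,9S)-15-(tert-butyldimethylsilyloxy)-12-methoxy-6,12-epoxygermacra-1(10),4,11(13)-trien-9-ol
Conditions: (R)-Me-CBS (0.5 equiv), catecholborane, toluene, −78 °C
Reagents that add atoms: none
Why: Corey–Bakshi–Shibata reduction should be 1,2-selective and, with the α-methyl alkenyl group as the large and C8H2 as the small substituent, the (R)-catalyst should deliver hydride to the face that gives the (9S)-allylic alcohol under reagent control.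

Step 20
Reactants: 25 (1(10)Z,4Z,6R,7R,9S)-15-(tert-butyldimethylsilyloxy)-12-methoxy-6,12-epoxygermacra-1(10),4,11(13)-trien-9-ol
Product: 26 (1(10)Z,4Z,6R,7R,9S)-9-acetoxy-15-(tert-butyldimethylsilyloxy)-12-methoxy-6,12-epoxygermacra-1(10),4,11(13)-triene
Conditions: Ac2O, Et3N, DMAP (cat.), CH2Cl2, rt
Reagents that add atoms: acetic anhydride, CC(=O)OC(C)=O
Why: Acetylation of the secondary allylic alcohol under basic conditions retains the C9 configuration and spares the acetal.

Step 21
Reactants: 26 (1(10)Z,4Z,6R,7R,9S)-9-acetoxy-15-(tert-butyldimethylsilyloxy)-12-methoxy-6,12-epoxygermacra-1(10),4,11(13)-triene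
Product: 27 (1(10)Z,4Z,6R,7R,9S)-9-acetoxy-12-methoxy-6,12-epoxygermacra-1(10),4,11(13)-trien-15-ol
Conditions: TBAF, AcOH, THF, 0 °C to rt
Reagents that add atoms: none
Why: Fluoride should cleave the primary TBS ether, the acetic acid buffer protecting the acetate, while the acetal is stable to these conditions.

Step 22
Reactants: 27 (1(10)Z,4Z,6R,7R,9S)-9-acetoxy-12-methoxy-6,12-epoxygermacra-1(10),4,11(13)-trien-15-ol
Product: 28 (1(10)Z,4Z,6R,7R,9S)-9-acetoxy-12-methoxy-15-(3-methylbutanoyloxy)-6,12-epoxygermacra-1(10),4,11(13)-triene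
Conditions: isovaleryl chloride, pyridine, DMAP (cat.), CH2Cl2, 0 °C
Reagents that add atoms: 3-methylbutanoyl chloride, CC(C)CC(=O)Cl
Why: Acylation of the primary allylic alcohol with the acid chloride is routine and installs the C15 ester.

Step 23
Reactants: 28 (1(10)Z,4Z,6R,7R,9S)-9-acetoxy-12-methoxy-15-(3-methylbutanoyloxy)-6,12-epoxygermacra-1(10),4,11(13)-triene
Product: 29 (1(10)Z,4Z,6R,7R,9S)-9-acetoxy-15-(3-methylbutanoyloxy)germacra-1(10),4,11(13)-trien-12,6-olide (target)
Conditions: Jones reagent (CrO3, aq. H2SO4), acetone, 0 °C, short contact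
Reagents that add atoms: water, O
Why: Jones reagent should hydrolyse the allylic lactol methyl ether and oxidise the lactol in the same flask to the α-methylene-γ-butyrolactone (Jones oxidation of a 2-alkoxy-3-methylenetetrahydrofuran), and no stereocentre is touched.

**Compound list**

1 | methyl 2-[bis(2,2,2-trifluoroethoxy)phosphoryl]acetate | COC(=O)CP(=O)(OCC(F)(F)F)OCC(F)(F)F | starting material
2 | 1-[(3-bromopropoxy)methyl]-4-methoxybenzene | COc1ccc(COCCCBr)cc1 | starting material
3 | methyl 2-[bis(2,2,2-trifluoroethoxy)phosphoryl]-5-[(4-methoxybenzyl)oxy]pentanoate (racemic) | COC(=O)C(CCCOCc1ccc(OC)cc1)P(=O)(OCC(F)(F)F)OCC(F)(F)F | intermediate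
4 | (S)-but-3-ene-1,2-diol | C=C[C@H](O)CO | starting material
5 | (S)-3,4-bis(triethylsilyloxy)but-1-ene | C=C[C@H](O[Si](CC)(CC)CC)CO[Si](CC)(CC)CC | intermediate
6 | (S)-2-(triethylsilyloxy)but-3-enal | C=C[C@H](O[Si](CC)(CC)CC)C=O | intermediate
7 | methyl (2Z,4S)-2-[3-(4-methoxybenzyloxy)propyl]-4-(triethylsilyloxy)hexa-2,5-dienoate | COC(=O)/C(CCCOCc1ccc(OC)cc1)=C\[C@@H](O[Si](CC)(CC)CC)C=C | intermediate
8 | (2Z,4S)-2-[3-(4-methoxybenzyloxy)propyl]-4-(triethylsilyloxy)hexa-2,5-dien-1-ol | OC/C(CCCOCc1ccc(OC)cc1)=C\[C@@H](O[Si](CC)(CC)CC)C=C | intermediate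
9 | (2Z,4S)-1-(tert-butyldimethylsilyloxy)-2-[3-(4-methoxybenzyloxy)propyl]-4-(triethylsilyloxy)hexa-2,5-diene | CC(C)(C)[Si](C)(C)OC/C(CCCOCc1ccc(OC)cc1)=C\[C@@H](O[Si](CC)(CC)CC)C=C | intermediate
10 | (4Z,6S)-4-[(tert-butyldimethylsilyloxy)methyl]-6-(triethylsilyloxy)octa-4,7-dien-1-ol | CC(C)(C)[Si](C)(C)OC/C(CCCO)=C\[C@@H](O[Si](CC)(CC)CC)C=C | intermediate
11 | (4Z,6S)-4-[(tert-butyldimethylsilyloxy)methyl]-6-(triethylsilyloxy)octa-4,7-dienal | CC(C)(C)[Si](C)(C)OC/C(CCC=O)=C\[C@@H](O[Si](CC)(CC)CC)C=C | intermediate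
12 | ethyl 2-[bis(2,2,2-trifluoroethoxy)phosphoryl]propanoate | CCOC(=O)C(C)P(=O)(OCC(F)(F)F)OCC(F)(F)F | starting material
13 | ethyl (2Z,6Z,8S)-6-[(tert-butyldimethylsilyloxy)methyl]-2-methyl-8-(triethylsilyloxy)deca-2,6,9-trienoate | CCOC(=O)/C(C)=C\CC/C(CO[Si](C)(C)C(C)(C)C)=C/[C@@H](O[Si](CC)(CC)CC)C=C | intermediate
14 | ethyl (2Z,6Z,8S)-6-[(tert-butyldimethylsilyloxy)methyl]-8-hydroxy-2-methyldeca-2,6,9-trienoate | CCOC(=O)/C(C)=C\CC/C(CO[Si](C)(C)C(C)(C)C)=C/[C@@H](O)C=C | intermediate
15 | 2-methylidenepropane-1,3-diol | C=C(CO)CO | starting material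
16 | 2-(hydroxymethyl)prop-2-en-1-yl acetate | C=C(CO)COC(C)=O | intermediate
17 | 2-formylprop-2-en-1-yl acetate | C=C(C=O)COC(C)=O | intermediate
18 | 2-(dimethoxymethyl)prop-2-en-1-yl acetate | COC(OC)C(=C)COC(C)=O | intermediate
19 | ethyl (2Z,6Z,8S)-8-{[2-(acetoxymethyl)-1-methoxyprop-2-en-1-yl]oxy}-6-[(tert-butyldimethylsilyloxy)methyl]-2-methyldeca-2,6,9-trienoate (acetal epimers) | CCOC(=O)/C(C)=C\CC/C(CO[Si](C)(C)C(C)(C)C)=C/[C@@H](OC(OC)C(=C)COC(C)=O)C=C | intermediate
20 | ethyl (2Z,6Z)-7-[(2R)-4-(acetoxymethyl)-5-methoxy-2,5-dihydrofuran-2-yl]-6-[(tert-butyldimethylsilyloxy)methyl]-2-methylhepta-2,6-dienoate (acetal epimers) | CCOC(=O)/C(C)=C\CC/C(CO[Si](C)(C)C(C)(C)C)=C/[C@H]1OC(OC)C(=C1)COC(C)=O | intermediate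
21 | (2Z,6Z)-6-[(tert-butyldimethylsilyloxy)methyl]-7-[(2R)-4-(hydroxymethyl)-5-methoxy-2,5-dihydrofuran-2-yl]-2-methylhepta-2,6-dienoic acid (acetal epimers) | OC(=O)/C(C)=C\CC/C(CO[Si](C)(C)C(C)(C)C)=C/[C@H]1OC(OC)C(=C1)CO | intermediate
22 | 12-membered lactone of 21 (C9–O–C13 ester, bridged by the 2-methoxy-2,5-dihydrofuran; 6R) | O=C1/C(C)=C\CC/C(CO[Si](C)(C)C(C)(C)C)=C/[C@H]2OC(OC)C(=C2)CO1 | intermediate
23 | 9-methylidene analogue of 22 (macrocyclic 2-alkoxydiene, exocyclic C9=C8H2) | C=C1/C(C)=C\CC/C(CO[Si](C)(C)C(C)(C)C)=C/[C@H]2OC(OC)C(=C2)CO1 | intermediate (not isolated)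
24 | (1(10)Z,4Z,6R,7R)-15-(tert-butyldimethylsilyloxy)-12-methoxy-6,12-epoxygermacra-1(10),4,11(13)-trien-9-one (C12 epimers) | C=C1C(OC)O[C@@H]2/C=C(\CO[Si](C)(C)C(C)(C)C)CC/C=C(/C)C(=O)C[C@H]12 | intermediate
25 | (1(10)Z,4Z,6R,7R,9S)-15-(tert-butyldimethylsilyloxy)-12-methoxy-6,12-epoxygermacra-1(10),4,11(13)-trien-9-ol | C=C1C(OC)O[C@@H]2/C=C(\CO[Si](C)(C)C(C)(C)C)CC/C=C(/C)[C@@H](O)C[C@H]12 | intermediate
26 | (1(10)Z,4Z,6R,7R,9S)-9-acetoxy-15-(tert-butyldimethylsilyloxy)-12-methoxy-6,12-epoxygermacra-1(10),4,11(13)-triene | C=C1C(OC)O[C@@H]2/C=C(\CO[Si](C)(C)C(C)(C)C)CC/C=C(/C)[C@@H](OC(C)=O)C[C@H]12 | intermediate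
27 | (1(10)Z,4Z,6R,7R,9S)-9-acetoxy-12-methoxy-6,12-epoxygermacra-1(10),4,11(13)-trien-15-ol | C=C1C(OC)O[C@@H]2/C=C(\CO)CC/C=C(/C)[C@@H](OC(C)=O)C[C@H]12 | intermediate
28 | (1(10)Z,4Z,6R,7R,9S)-9-acetoxy-12-methoxy-15-(3-methylbutanoyloxy)-6,12-epoxygermacra-1(10),4,11(13)-triene | C=C1C(OC)O[C@@H]2/C=C(\COC(=O)CC(C)C)CC/C=C(/C)[C@@H](OC(C)=O)C[C@H]12 | intermediate
29 | (1(10)Z,4Z,6R,7R,9S)-9-acetoxy-15-(3-methylbutanoyloxy)germacra-1(10),4,11(13)-trien-12,6-olide | C=C1C(=O)O[C@@H]2/C=C(\COC(=O)CC(C)C)CC/C=C(/C)[C@@H](OC(C)=O)C[C@H]12 | target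

**Totals**

Total step count: 23. Longest linear sequence: 19 steps (4 to 29; steps 2–10 and 14–23).

**Steps most likely to fail**

Step 18 (proposed new method). The acid- and heat-sensitive 2-alkoxydiene may be protonated, undergo a [1,5]-hydrogen shift, or lose methanol from the dihydrofuran acetal before the sigmatropic shift occurs. The fallback avoids the enol ether and the high temperature and uses known reaction types. It sets out from 20. An intramolecular Claisen condensation of the acetate enolate onto the C9 ethyl ester (LiHMDS, THF, −78 to 0 °C, high dilution) should give the 14-membered allyl β-keto lactone F1. Its dianion (LDA, 2.2 equiv, THF, −78 °C to reflux) should undergo the Carroll (ester-enolate Claisen) shift, the mode in which macrolide ring contractions are established, under the same tether control, to the ring-contracted β-keto acid F2. F2 should lose carbon dioxide on buffered acidification and gentle warming and comes back to the route at 24.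

Step 4. The α-silyloxy β,γ-unsaturated aldehyde 6 may epimerise at C6 or move its vinyl double bond into conjugation before it is olefinated. The fallback never liberates the free aldehyde in the absence of the olefinating agent. It sets out from 3. Methyl (S)-2-hydroxybut-3-enoate F3 is silylated (TESCl, imidazole) to the triethylsilyl ether F4. F4 is reduced with DIBAL-H (1 equiv, −78 °C) to the aluminium hemiacetal and transferred cold onto the preformed potassium salt of 3 (KHMDS, 18-crown-6), so that reduction and Still–Gennari olefination run in tandem. The sequence comes back at 7.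

Step 17. The activated allylic alcohol may oligomerise, be captured in an SN2′ sense at C7, or ionise instead of closing the strained bridged 12-membered ring. The fallback reverses the polarity and makes the carboxylate the nucleophile towards an allylic halide, without ever activating the acid. It sets out from 20. Ethanolysis of the acetate (K2CO3, EtOH, 0 °C) should give the hydroxy ester F5; Corey–Kim chlorination (NCS, Me2S, CH2Cl2, −20 °C) the allylic chloride F6; neutral ester cleavage (Me3SnOH, 1,2-dichloroethane, 70 °C) the chloro acid F7. Caesium carboxylate alkylation (Cs2CO3, DMF, high dilution) should then close the ring and come back at 22.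

**Further compounds**

F1 | step 18 | 14-membered allyl β-keto lactone (C13–O–CO–C8H2–C9(=O)–C10, bridged by the 2-methoxy-2,5-dihydrofuran) | O=C1CC(=O)/C(C)=C\CC/C(CO[Si](C)(C)C(C)(C)C)=C/[C@H]2OC(OC)C(=C2)CO1
F2 | step 18 | 8-carboxy derivative of 24 (ring-contracted β-keto acid, C8 epimers) | C=C1C(OC)O[C@@H]2/C=C(\CO[Si](C)(C)C(C)(C)C)CC/C=C(/C)C(=O)C(C(=O)O)[C@H]12
F3 | step 4 | methyl (S)-2-hydroxybut-3-enoate | C=C[C@H](O)C(=O)OC
F4 | step 4 | methyl (S)-2-(triethylsilyloxy)but-3-enoate | C=C[C@H](O[Si](CC)(CC)CC)C(=O)OC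
F5 | step 17 | ethyl (2Z,6Z)-6-[(tert-butyldimethylsilyloxy)methyl]-7-[(2R)-4-(hydroxymethyl)-5-methoxy-2,5-dihydrofuran-2-yl]-2-methylhepta-2,6-dienoate | CCOC(=O)/C(C)=C\CC/C(CO[Si](C)(C)C(C)(C)C)=C/[C@H]1OC(OC)C(=C1)CO
F6 | step 17 | ethyl (2Z,6Z)-6-[(tert-butyldimethylsilyloxy)methyl]-7-[(2R)-4-(chloromethyl)-5-methoxy-2,5-dihydrofuran-2-yl]-2-methylhepta-2,6-dienoate | CCOC(=O)/C(C)=C\CC/C(CO[Si](C)(C)C(C)(C)C)=C/[C@H]1OC(OC)C(=C1)CCl
F7 | step 17 | (2Z,6Z)-6-[(tert-butyldimethylsilyloxy)methyl]-7-[(2R)-4-(chloromethyl)-5-methoxy-2,5-dihydrofuran-2-yl]-2-methylhepta-2,6-dienoic acid | OC(=O)/C(C)=C\CC/C(CO[Si](C)(C)C(C)(C)C)=C/[C@H]1OC(OC)C(=C1)CCl
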